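**Remark (assumption).** The target has no stereocentre, and the aryl group on C2 is symmetric about the C2–C1′ bond, so there is no stereogenic axis either. The compound is achiral; "single enantiomer" is read as the one constitution written in the SMILES, and no step needs stereocontrol.

## Structural features

The target (16) is a 2-arylbenzofuran. The benzofuran (O1, C2, C3, C3a, C4–C7, C7a) carries a hydroxyl at C6 and a prenyl group at C7, and is joined through C2 to C1′ of a resorcinol ring with hydroxyls at C3′ and C5′ and prenyl groups at C2′ and C6′. No stereocentres are present. Each of the three phenols sits ortho to a prenyl group, so the compound is prone to acid-induced chroman formation and to oxidation, and it rules out hydrogenolysis and strong Lewis acids. The real difficulties are the C2–C1′ bond, flanked by two ortho prenyl groups, and the placement of the three prenyl groups (C7 between the oxygen-bearing C6 and the ring fusion; C2′/C6′ next to the junction and not at C4′ between the two oxygens). The key step uses the fact that O1–C2–C3 of the furan is the O–C–C unit of an aryl methyl ketone enolate whose aryl group is the resorcinol ring. C3a and C7a are adjacent benzo carbons that can carry two different halogens. Both ring-forming bonds (C3–C3a and O1–C7a) then come from one ketone and one ortho-bromo-iodoarene, and the crowded C2–C1′ bond exists from the start as an aryl–carbonyl bond.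

## Logic of the disconnections

**16 ⇐ 15.** The three phenolic O–H bonds are traced back to three aryl O–CH2OCH3 acetal bonds. Free phenols would be deprotonated in the basic Pd-catalysed ring construction, whereas acetals survive alkoxide, organolithium and Pd(0) and also serve as the directing group needed earlier. The gain is a neutral penultimate compound. The demand is that the last step cleaves three acetals without protonating any of the three prenyl olefins ortho to the freed phenols.

**15 ⇐ 7 + 13.** The cuts are C3–C3a and O1–C7a, which removes the furan ring and divides the molecule into two arenes of similar size. Mapping 13 onto 16: its iodine-bearing carbon becomes C3a and its bromine-bearing carbon C7a; the prenyl-bearing carbon next to C–Br becomes C7 and the oxygen-bearing carbon next to that becomes C6. This matches 16, so neither partner needs a constitutional correction. The forward step must react at C–I before C–Br, arylate the only enolisable position of 7 once, and then close through oxygen.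

**13 ⇐ 9 + 10, and 9 ⇐ 8.** The aryl–CH2 bond of the C7 prenyl group is cut, then the acetal O–CH2 bond. This leads to a commercial bromo-iodophenol in which both halogens are already in place. The forward step must metalate only the C–H flanked by the acetal oxygen and bromine, without touching C–I or C–Br, and must alkylate 10 at its unsubstituted terminus.

**7 ⇐ 6 ⇐ 4.** After removal of the two acetals, both aryl–CH2 bonds (C2′–CH2 and C6′–CH2) are cut in a retro-[3,3] sense to the two aryl O–C(CH3)2 bonds of 4. This is the point where the precursor design is improved: the acetyl carbon is present from the outset, so no cross-coupling at a doubly flanked aryl C–O bond, no organotin reagent, no statistical C-alkylation of a triphenol and no selective protection of one phenol among three are needed. The forward step must send each migrating allyl unit to the ring carbon next to the acetyl group (C2′/C6′) and not to the carbon between the two oxygens (C4′).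

**4 ⇐ 3 ⇐ 1 + 2.** The terminal alkenes are taken back to alkynes, and the two O–C(tertiary) bonds are cut to give a commercial dihydroxyacetophenone and a commercial tertiary propargylic chloride. The forward steps must O-alkylate at a tertiary carbon without elimination and stop the hydrogenation at the alkene.

## Other disconnections considered

**Alternative 1:** Michael–Claisen annulation followed by aromatisation.
- Cut: C1′–C6′ and C4′–C5′, so the resorcinol ring is built last from acyclic carbon.
- Forward key step: the sodium enolate of A2 adds to the β-carbon of enone A1; the methyl ketone enolate of the adduct then closes onto one ester to give the cyclohexane-1,3-dione A3. Ester cleavage, decarboxylation, dehydrogenation to the resorcinol and acetal removal would follow.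
- In favour: no bond is made to a pre-formed crowded arene, all ring carbons arrive with their substituents, and only enolate chemistry is needed.
- Against: the Michael step joins a fully substituted malonate carbon to the β-carbon of an α-branched enone, a hindered and reversible addition. A1 itself needs an aldol condensation at the internal methylene of a methyl ketone, not at its methyl group. A3 is one oxidation level below the arene, so a dehydrogenation must be run in the presence of three prenyl olefins and an electron-rich benzofuran, which the usual reagents (halogens, quinones, hot palladium) attack first.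
- Comparison: on structure the plans are equal, since neither makes the C2–C1′ bond by a hindered biaryl coupling. Alternative 1 is better in needing no precious metal in its key step. On mechanism the chosen plan is redox-neutral throughout and Alternative 1 is not. On step economy Alternative 1 needs at least three operations after its key step against one, plus a separate benzofuran synthesis before it, so it is longer.

**Alternative 2:** Danheiser benzannulation.
- Cut: C3′–C4′ and C5′–C6′ (C2′–C3′ is broken and re-formed on the way).
- Forward key step: thermolysis of cyclobutenone A4 gives a vinylketene that adds silyloxyalkyne A5 in a [2+2] sense. 4π-opening and 6π-closure of the new cyclobutenone give the pentasubstituted phenol A6, and fluoride would then remove the two silyl ethers.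
- In favour: the substitution pattern of the ring is fixed by the pericyclic cascade and cannot leak to a regioisomer, the conditions are neutral and thermal, and the end game is a fluoride desilylation.
- Against: A4 is a 2,3,4-trisubstituted cyclobutenone with an sp3 carbon bearing a prenyl group. Its most direct source, a ketene–alkyne cycloaddition, has its own regiochemical and ketene-dimerisation problems, and the vinylketene from a 4-substituted cyclobutenone is more hindered toward A5.
- Comparison: on structure the plans are equal in avoiding a hindered coupling at C1′. Alternative 2 is better in its last step, because fluoride cannot cyclise an ortho-prenylphenol whereas the acid of the chosen plan can. On mechanism both rely on known reaction types (four pericyclic events against two Pd cycles). On step economy the count after the key step is equal, but the benzofuran must be made separately and then carried into a strained ring, so the route before the key step is clearly longer.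

**Alternative 3:** Catellani three-component assembly.
- Cut: C2′–CH2, C6′–CH2 and C1′–C2, with no ring closed.
- Forward key step: Pd with a strained-olefin co-catalyst turns iodoarene A7 into a palladacycle that is alkylated at both ortho carbons by two molecules of bromide A8. Extrusion of the co-catalyst and Suzuki-type termination with boronate A9 at the ipso carbon give A10. Unmasking of the two tertiary silyl ethers, dehydration to the prenyl olefins and acetal removal would follow.
- In favour: three bonds at the most congested atom are formed in one operation from a simple iodoarene.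
- Against: the side chains arrive in the wrong functional state. Two tertiary alcohols must be dehydrated to the trisubstituted olefin without forming the isopropenyl isomer, and without acid that would close chromans. A 2-benzofuranyl boronate is prone to protodeboronation under base and must intercept a di-ortho-alkylated arylpalladium. A9 needs a full benzofuran synthesis, so the ring construction performed by the chosen key step is still required elsewhere.
- Comparison: Alternative 3 is better in convergence and in bonds formed per step, and the arene half needs fewer steps than 7. The plans are equal in the final deprotection (the same three acetals). Alternative 3 is worse in the three extra operations after its key step and in the olefin-regiochemistry risk; on mechanism it forms C2–C1′ at the most hindered stage, whereas the chosen plan never has to form that bond.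

Key step: step 7

## Route

Handling note: chloromethyl methyl ether is a volatile alkylating carcinogen. It is used in a closed system and residues are quenched with aqueous ammonia.

Step 1
Reactants: 1 1-(3,5-dihydroxyphenyl)ethanone; 2 3-chloro-3-methylbut-1-yne
Product: 3 1-[3,5-bis(2-methylbut-3-yn-2-yloxy)phenyl]ethanone
Conditions: 2 (3.0 equiv), DBU (3.0 equiv), CuCl2·2H2O (1 mol %), MeCN, 0 °C → rt
Reagents that add atoms: none
Why: Copper-catalysed propargylic etherification of phenols: a copper acetylide/allenylidene-type electrophile is captured by the phenoxide at the tertiary carbon. The amidine base is too weak to enolise the methyl ketone, and the two equivalent phenols both react.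

Step 2
Reactants: 3 1-[3,5-bis(2-methylbut-3-yn-2-yloxy)phenyl]ethanone
Product: 4 1-[3,5-bis(2-methylbut-3-en-2-yloxy)phenyl]ethanone
Conditions: H2 (1 atm), Lindlar catalyst, quinoline, EtOAc, rt, stopped after 2 equiv H2
Reagents that add atoms: none
Why: Lindlar semi-hydrogenation of terminal alkynes stops at the alkene when poisoned with quinoline. The aryl ketone and the tertiary allylic C–O bonds are not reduced under these conditions.

Step 3
Reactants: 4 1-[3,5-bis(2-methylbut-3-en-2-yloxy)phenyl]ethanone
Product: 6 1-[3,5-dihydroxy-2,6-bis(3-methylbut-2-en-1-yl)phenyl]ethanone, via mono-rearranged phenol 5 (not isolated)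
Conditions: PhNEt2, 135 °C, Ar
Reagents that add atoms: none
Why: Two successive aromatic Claisen [3,3] rearrangements of 1,1-dimethylallyl aryl ethers place a normal prenyl group ortho to each oxygen. A meta acyl group directs the migration toward itself and a meta oxygen donor directs it away, so both effects steer each shift to C2/C6 and not to C4. The basic amine solvent suppresses acid-catalysed chroman formation; no stereocentre is formed.

Step 4
Reactants: 6 1-[3,5-dihydroxy-2,6-bis(3-methylbut-2-en-1-yl)phenyl]ethanone
Product: 7 1-[3,5-bis(methoxymethoxy)-2,6-bis(3-methylbut-2-en-1-yl)phenyl]ethanone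
Conditions: MOMCl (3 equiv), i-Pr2NEt (4 equiv), CH2Cl2, 0 °C → rt
Reagents that add atoms: chloromethyl methyl ether (MOMCl), COCCl
Why: O-Alkylation of both phenols with an α-chloro ether (MOM protection) under a hindered amine base that does not enolise the ketone. The acetals tolerate the alkoxide/Pd conditions of step 7.

Step 5
Reactants: 8 3-bromo-4-iodophenol
Product: 9 2-bromo-1-iodo-4-(methoxymethoxy)benzene
Conditions: MOMCl (1.3 equiv), i-Pr2NEt (1.6 equiv), CH2Cl2, 0 °C → rt
Reagents that add atoms: chloromethyl methyl ether (MOMCl), COCCl
Why: MOM protection of the phenol. The acetal oxygen is then the directing group for the metalation in step 6.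

Step 6
Reactants: 9 2-bromo-1-iodo-4-(methoxymethoxy)benzene; 10 1-bromo-3-methylbut-2-ene (prenyl bromide)
Product: 13 2-bromo-1-iodo-4-(methoxymethoxy)-3-(3-methylbut-2-en-1-yl)benzene, via aryllithium 11 (not isolated), via arylcopper 12 (not isolated)
Conditions: LDA (1.1 equiv), THF, −78 °C (9 added to the base); CuBr·SMe2 (1.1 equiv), −78 °C; 10 (1.5 equiv), −78 → 0 °C
Reagents that add atoms: none
Why: Directed ortho-metalation. The C–H flanked by the acetal oxygen and bromine is the most acidic, a lithium amide does not exchange with C–I or C–Br, and at −78 °C the ortho-bromoaryllithium does not lose lithium bromide. Transmetalation to copper and allylic substitution at the unsubstituted carbon of 10 (SN2; attack at the disubstituted terminus is disfavoured for this doubly flanked arylcopper) gives the linear prenyl group.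

Step 7
Reactants: 7 1-[3,5-bis(methoxymethoxy)-2,6-bis(3-methylbut-2-en-1-yl)phenyl]ethanone; 13 2-bromo-1-iodo-4-(methoxymethoxy)-3-(3-methylbut-2-en-1-yl)benzene
Product: 15 2-[3,5-bis(methoxymethoxy)-2,6-bis(3-methylbut-2-en-1-yl)phenyl]-6-(methoxymethoxy)-7-(3-methylbut-2-en-1-yl)-1-benzofuran, via bromo deoxybenzoin 14 (not isolated)
Conditions: 7 (1.15 equiv), 13 (1.0 equiv), Pd2(dba)3 (2.5 mol %), DPEphos (6 mol %), NaOt-Bu (2.5 equiv), toluene, 80 → 110 °C
Reagents that add atoms: none
Why: Pd(0)/DPEphos adds oxidatively to the C–I bond of 13 much faster than to the C–Br bond, which is also flanked on both sides; the sodium enolate of 7, which can form only at the methyl group, then displaces iodide on Pd, and C–C reductive elimination gives 14 (C3–C3a). 14 is several pK units more acidic than 7 and is enolised at once; Pd(0) now inserts into the C–Br bond, the (Z)-enolate oxygen binds to give a six-membered oxapalladacycle (Pd, O1, C2, C3, C3a, C7a), and C–O reductive elimination closes the five-membered furan ring (O1–C7a). The closest known reaction type is the domino ketone α-arylation/intramolecular enolate O-arylation of 1,2-dihaloarenes to benzofurans, together with the Pd-catalysed cyclisation of 2-haloaryl ketones with wide-bite-angle bisphosphines. The ring closes by intramolecular O-arylation, a 1,5-closure across O1, C2, C3, C3a and C7a; no stereocentre is formed. Halogen selectivity is secured by bond strength and by the hindrance at C–Br. Mono-arylation is secured by the fast intramolecular second event, the slight excess of 7 and the shielding of the carbonyl by the 2,6-diprenylaryl group. O- over C-attack in the second event is secured by ring size, since C-attack would need a benzocyclobutene. The acetals and the prenyl olefins are inert to alkoxide and Pd(0), and the arylpalladium next to the C7 prenyl group could insert that olefin only through a strained 4-exo or 5-endo path.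

Step 8
Reactants: 15 2-[3,5-bis(methoxymethoxy)-2,6-bis(3-methylbut-2-en-1-yl)phenyl]-6-(methoxymethoxy)-7-(3-methylbut-2-en-1-yl)-1-benzofuran
Product: 16 5-[6-hydroxy-7-(3-methylbut-2-en-1-yl)-1-benzofuran-2-yl]-4,6-bis(3-methylbut-2-en-1-yl)benzene-1,3-diol
Conditions: HCl (1.25 M in MeOH, 0.3 equiv per acetal), MeOH–THF 4:1, 0 → 40 °C, monitored; NaHCO3 quench
Reagents that add atoms: none
Why: Acid-catalysed transacetalisation of aryl MOM ethers to methanol, with the acetal carbon leaving as dimethoxymethane. Aryl MOM ethers solvolyse at acid strengths well below those needed to protonate a trisubstituted olefin, so dilute acid at or below 40 °C should free the three phenols without closing chromans.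

## Compound list

1 | 1-(3,5-dihydroxyphenyl)ethanone | CC(=O)c1cc(O)cc(O)c1 | starting material
2 | 3-chloro-3-methylbut-1-yne | CC(C)(Cl)C#C | starting material
3 | 1-[3,5-bis(2-methylbut-3-yn-2-yloxy)phenyl]ethanone | CC(=O)c1cc(OC(C)(C)C#C)cc(OC(C)(C)C#C)c1 | intermediate
4 | 1-[3,5-bis(2-methylbut-3-en-2-yloxy)phenyl]ethanone | CC(=O)c1cc(OC(C)(C)C=C)cc(OC(C)(C)C=C)c1 | intermediate
5 | 1-[3-hydroxy-5-(2-methylbut-3-en-2-yloxy)-2-(3-methylbut-2-en-1-yl)phenyl]ethanone | CC(=O)c1cc(OC(C)(C)C=C)cc(O)c1CC=C(C)C | intermediate
6 | 1-[3,5-dihydroxy-2,6-bis(3-methylbut-2-en-1-yl)phenyl]ethanone | CC(=O)c1c(CC=C(C)C)c(O)cc(O)c1CC=C(C)C | intermediate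
7 | 1-[3,5-bis(methoxymethoxy)-2,6-bis(3-methylbut-2-en-1-yl)phenyl]ethanone | CC(=O)c1c(CC=C(C)C)c(OCOC)cc(OCOC)c1CC=C(C)C | intermediate
8 | 3-bromo-4-iodophenol | Oc1ccc(I)c(Br)c1 | starting material
9 | 2-bromo-1-iodo-4-(methoxymethoxy)benzene | COCOc1ccc(I)c(Br)c1 | intermediate
10 | 1-bromo-3-methylbut-2-ene (prenyl bromide) | CC(C)=CCBr | starting material
11 | [2-bromo-3-iodo-6-(methoxymethoxy)phenyl]lithium | [Li]c1c(OCOC)ccc(I)c1Br | intermediate
12 | [2-bromo-3-iodo-6-(methoxymethoxy)phenyl]copper | [Cu]c1c(OCOC)ccc(I)c1Br | intermediate
13 | 2-bromo-1-iodo-4-(methoxymethoxy)-3-(3-methylbut-2-en-1-yl)benzene | COCOc1ccc(I)c(Br)c1CC=C(C)C | intermediate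
14 | 1-[3,5-bis(methoxymethoxy)-2,6-bis(3-methylbut-2-en-1-yl)phenyl]-2-[2-bromo-4-(methoxymethoxy)-3-(3-methylbut-2-en-1-yl)phenyl]ethanone | CC(C)=CCc1c(OCOC)cc(OCOC)c(CC=C(C)C)c1C(=O)Cc1ccc(OCOC)c(CC=C(C)C)c1Br | intermediate
15 | 2-[3,5-bis(methoxymethoxy)-2,6-bis(3-methylbut-2-en-1-yl)phenyl]-6-(methoxymethoxy)-7-(3-methylbut-2-en-1-yl)-1-benzofuran | CC(C)=CCc1c(OCOC)cc(OCOC)c(CC=C(C)C)c1-c1cc2ccc(OCOC)c(CC=C(C)C)c2o1 | intermediate
16 | 5-[6-hydroxy-7-(3-methylbut-2-en-1-yl)-1-benzofuran-2-yl]-4,6-bis(3-methylbut-2-en-1-yl)benzene-1,3-diol | CC(C)=CCc1c(O)cc(O)c(CC=C(C)C)c1-c1cc2ccc(O)c(CC=C(C)C)c2o1 | target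

## Step count and least certain steps

Total: 8 steps. Longest linear sequence: 6 steps (1 → 3 → 4 → 6 → 7 → 15 → 16, i.e. steps 1, 2, 3, 4, 7, 8). The dihalide branch (steps 5 and 6) joins at step 7.

**Step 7 (key step).** The most likely failure is a stall after the C-arylation: oxidative addition and C–O reductive elimination at the doubly flanked C–Br bond may be slow, which would let hydrodebromination, or insertion of the arylpalladium into the neighbouring prenyl olefin, compete. Fallback, setting out from 7 and returning at 15:
- 7 would be converted by enol phosphate formation and elimination (LDA, ClP(O)(OEt)2; then LDA) through diethyl 1-[3,5-bis(methoxymethoxy)-2,6-bis(3-methylbut-2-en-1-yl)phenyl]ethenyl phosphate F1 into 3-ethynyl-1,5-bis(methoxymethoxy)-2,4-bis(3-methylbut-2-en-1-yl)benzene F2.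
- Sonogashira coupling of F2 with 13 at the C–I bond (PdCl2(PPh3)2, CuI, Et3N, rt) should give 2-bromo-1-{[3,5-bis(methoxymethoxy)-2,6-bis(3-methylbut-2-en-1-yl)phenyl]ethynyl}-4-(methoxymethoxy)-3-(3-methylbut-2-en-1-yl)benzene F3.
- Pd-catalysed hydroxylation of the C–Br bond (Pd2(dba)3, t-BuXPhos, KOH, dioxane–H2O, 100 °C) would pass through 6-{[3,5-bis(methoxymethoxy)-2,6-bis(3-methylbut-2-en-1-yl)phenyl]ethynyl}-3-(methoxymethoxy)-2-(3-methylbut-2-en-1-yl)phenol F4, which should cyclise 5-endo-dig under the basic conditions to 15.

This moves the C–C bond formation to an unhindered sp carbon and lets hydroxide, not a bulky enolate, attack the hindered position.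

**Step 3.** The risk is regiochemical leakage: one allyl unit may migrate to C4 between the two oxygens. A second risk is cyclisation of a freshly formed ortho-prenylphenol to a chroman on prolonged heating. Fallback, setting out from 1 and returning at 7:
- 1 would be protected (MOMCl, i-Pr2NEt) to 1-[3,5-bis(methoxymethoxy)phenyl]ethanone F5.
- F5 would be iodinated twice para to each oxygen (NIS, 2.2 equiv, MeCN) to 1-[2,6-diiodo-3,5-bis(methoxymethoxy)phenyl]ethanone F6.
- A double Stille coupling of F6 with tributyl(3-methylbut-2-en-1-yl)stannane (Pd2(dba)3, P(t-Bu)3, CsF, dioxane, 90 °C) would give 7.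

The positions are then fixed by electrophilic substitution and cross-coupling, not by a sigmatropic shift, at the cost of a tin reagent.

**Step 6.** The likely failures are attack of the arylcopper at the disubstituted terminus of 10 (SN2′, giving the 1,1-dimethylallyl isomer), and loss of lithium bromide from 11 to an aryne or iodine scrambling if the temperature drifts. The second is controlled by inverse addition at −78 °C. Fallback, setting out from 9 and returning at 13: the metalation is run as in step 6 (through 11 and 12) but quenched with allyl bromide, which has no α/γ ambiguity, to give 2-bromo-1-iodo-4-(methoxymethoxy)-3-(prop-2-en-1-yl)benzene F7. Cross-metathesis of F7 with excess 2-methylbut-2-ene (second-generation Grubbs catalyst, CH2Cl2, 40 °C) would convert the allyl into the prenyl group of 13.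

**Step 8.** The risk is acid-promoted addition of a freed phenol across its ortho prenyl olefin (chroman formation), or capture of the formaldehyde equivalent by the electron-rich resorcinol ring, before all three acetals are gone. Fallback, setting out from 15 and returning at 16: the acetals are exchanged for silyl groups without protic acid (TMSOTf, 2,2′-bipyridyl, MeCN, 0 °C) to give 2-[2,6-bis(3-methylbut-2-en-1-yl)-3,5-bis(trimethylsilyloxy)phenyl]-7-(3-methylbut-2-en-1-yl)-6-(trimethylsilyloxy)-1-benzofuran F8. The aryl silyl ethers of F8 are then hydrolysed with water at neutral pH to 16. The cleavage thus runs by buffered silyl transfer and not by protic solvolysis.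

## Further compounds

F1 | step 7 | diethyl 1-[3,5-bis(methoxymethoxy)-2,6-bis(3-methylbut-2-en-1-yl)phenyl]ethenyl phosphate | C=C(OP(=O)(OCC)OCC)c1c(CC=C(C)C)c(OCOC)cc(OCOC)c1CC=C(C)C
F2 | step 7 | 3-ethynyl-1,5-bis(methoxymethoxy)-2,4-bis(3-methylbut-2-en-1-yl)benzene | C#Cc1c(CC=C(C)C)c(OCOC)cc(OCOC)c1CC=C(C)C
F3 | step 7 | 2-bromo-1-{[3,5-bis(methoxymethoxy)-2,6-bis(3-methylbut-2-en-1-yl)phenyl]ethynyl}-4-(methoxymethoxy)-3-(3-methylbut-2-en-1-yl)benzene | COCOc1ccc(C#Cc2c(CC=C(C)C)c(OCOC)cc(OCOC)c2CC=C(C)C)c(Br)c1CC=C(C)C
F4 | step 7 | 6-{[3,5-bis(methoxymethoxy)-2,6-bis(3-methylbut-2-en-1-yl)phenyl]ethynyl}-3-(methoxymethoxy)-2-(3-methylbut-2-en-1-yl)phenol | COCOc1ccc(C#Cc2c(CC=C(C)C)c(OCOC)cc(OCOC)c2CC=C(C)C)c(O)c1CC=C(C)C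
F5 | step 3 | 1-[3,5-bis(methoxymethoxy)phenyl]ethanone | CC(=O)c1cc(OCOC)cc(OCOC)c1
F6 | step 3 | 1-[2,6-diiodo-3,5-bis(methoxymethoxy)phenyl]ethanone | CC(=O)c1c(I)c(OCOC)cc(OCOC)c1I
F7 | step 6 | 2-bromo-1-iodo-4-(methoxymethoxy)-3-(prop-2-en-1-yl)benzene | COCOc1ccc(I)c(Br)c1CC=C
F8 | step 8 | 2-[2,6-bis(3-methylbut-2-en-1-yl)-3,5-bis(trimethylsilyloxy)phenyl]-7-(3-methylbut-2-en-1-yl)-6-(trimethylsilyloxy)-1-benzofuran | CC(C)=CCc1c(O[Si](C)(C)C)cc(O[Si](C)(C)C)c(CC=C(C)C)c1-c1cc2ccc(O[Si](C)(C)C)c(CC=C(C)C)c2o1
A1 | alternative 1 | (3E)-3-{[6-(methoxymethoxy)-7-(3-methylbut-2-en-1-yl)-1-benzofuran-2-yl]methylidene}-6-methylhept-5-en-2-one | CC(=O)/C(CC=C(C)C)=C/c1cc2ccc(OCOC)c(CC=C(C)C)c2o1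
A2 | alternative 1 | diethyl 2-(3-methylbut-2-en-1-yl)propanedioate | CCOC(=O)C(CC=C(C)C)C(=O)OCC
A3 | alternative 1 | ethyl 2-[6-(methoxymethoxy)-7-(3-methylbut-2-en-1-yl)-1-benzofuran-2-yl]-1,3-bis(3-methylbut-2-en-1-yl)-4,6-dioxocyclohexane-1-carboxylate (mixture of diastereomers) | CCOC(=O)C1(CC=C(C)C)C(=O)CC(=O)C(CC=C(C)C)C1c1cc2ccc(OCOC)c(CC=C(C)C)c2o1
A4 | alternative 2 | 2,4-bis(3-methylbut-2-en-1-yl)-3-[7-(3-methylbut-2-en-1-yl)-6-(triisopropylsilyloxy)-1-benzofuran-2-yl]cyclobut-2-en-1-one (racemic) | O=C1C(CC=C(C)C)=C(c2cc3ccc(O[Si](C(C)C)(C(C)C)C(C)C)c(CC=C(C)C)c3o2)C1CC=C(C)C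
A5 | alternative 2 | (ethynyloxy)triisopropylsilane | C#CO[Si](C(C)C)(C(C)C)C(C)C
A6 | alternative 2 | 2,4-bis(3-methylbut-2-en-1-yl)-3-[7-(3-methylbut-2-en-1-yl)-6-(triisopropylsilyloxy)-1-benzofuran-2-yl]-5-(triisopropylsilyloxy)phenol | CC(C)=CCc1c(O)cc(O[Si](C(C)C)(C(C)C)C(C)C)c(CC=C(C)C)c1-c1cc2ccc(O[Si](C(C)C)(C(C)C)C(C)C)c(CC=C(C)C)c2o1
A7 | alternative 3 | 1-iodo-3,5-bis(methoxymethoxy)benzene | COCOc1cc(I)cc(OCOC)c1
A8 | alternative 3 | [(4-bromo-2-methylbutan-2-yl)oxy]triethylsilane | CC[Si](CC)(CC)OC(C)(C)CCBr
A9 | alternative 3 | 2-[6-(methoxymethoxy)-7-(3-methylbut-2-en-1-yl)-1-benzofuran-2-yl]-4,4,5,5-tetramethyl-1,3,2-dioxaborolane | COCOc1ccc2cc(B3OC(C)(C)C(C)(C)O3)oc2c1CC=C(C)C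
A10 | alternative 3 | 2-[3,5-bis(methoxymethoxy)-2,6-bis(3-methyl-3-triethylsilyloxybutyl)phenyl]-6-(methoxymethoxy)-7-(3-methylbut-2-en-1-yl)-1-benzofuran | CC(C)(O[Si](CC)(CC)CC)CCc1c(OCOC)cc(OCOC)c(CCC(C)(C)O[Si](CC)(CC)CC)c1-c1cc2ccc(OCOC)c(CC=C(C)C)c2o1
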